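The readings were generated by integration on assumed constants; noise was put on by code.

At late times Thursday's run is still making product, 2.2 percentage points between 8.00 min and 12.0 min, although its impurity equals 41.9 % of its catalyst charge.

all flasks: free catalyst 0.2 mol%
- Thursday's: starting material 3.7 mM; partner 1 equiv; impurity 3.1 µM; run made earlier
- Tuesday's: starting material 22 mM; partner 1 equiv; impurity 3.1 µM; run made earlier
- Sunday's: starting material 10 mM; partner 1 equiv; impurity 3.8 µM; run made earlier
- blue: starting material 10 mM; partner 1.00 equiv; impurity 6.0 µM; time 12 min
- ochre: starting material 10 mM; partner 1.00 equiv; impurity 3.1 µM; time 12 min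
- grey: starting material 10 mM; partner 1.50 equiv; impurity 12 µM; time 12 min
- green: starting material 20 mM; partner 3.00 equiv; impurity 3.1 µM; time 12 min
- amber: starting material 2.5 mM; partner 1.00 equiv; impurity 1.0 µM; time 12 min
- red: starting material 20 mM; partner 0.250 equiv; impurity 3.1 µM; time 12 min

| run | time / min | product / % |
|---|---|---|
| Thursday's | 1.00 | 0.8 |
| Thursday's | 3.00 | 2.2 |
| Thursday's | 6.00 | 3.9 |
| Thursday's | 8.00 | 5.1 |
| Thursday's | 12.0 | 7.3 |
| Tuesday's | 2.50 | 30.5 |
| Tuesday's | 5.00 | 44.8 |
| Tuesday's | 8.00 | 54.3 |
| Tuesday's | 10.0 | 57.9 |
| Tuesday's | 12.0 | 61.6 |
| Sunday's | 1.00 | 4.7 |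
| Sunday's | 2.00 | 8.5 |
| Sunday's | 3.00 | 11.8 |
| Sunday's | 6.00 | 20.9 |
| Sunday's | 12.0 | 31.9 |

(scatter of a reading: 0.3 percentage points)

- the numbers in the tables scatter by 0.3 percentage points (one standard deviation)
- a reading or a percentage of product counts all its forms, free or not

* all flasks from highest to lowest amount of product, in percent of the starting material charged, at 12 min (blue / ochre / grey / green / amber / red)
* the amount of product, in percent of the starting material charged of the flask you put first, at 12 min
* the amount of product, in percent of the starting material charged of the flask you put last, at 12 min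

I read that late gain as follows: the impurity takes a fixed part of the catalyst and then stops, being the limiting reagent of that side reaction. So I reckon with two amounts, the impurity charged and the catalyst charged, and not with a time. For green, impurity over catalyst charged gives 7.75 %, and this ratio is what I call the poison share. The loading is a fraction of the starting material, so green charges 40.0 µM of catalyst and ochre 20.0 µM against the same 3.1 µM of impurity. Grey has the highest share, 60.0 %, yet even there the impurity charged is less than the catalyst charged. I put green first, with 92.2 % of its catalyst escaping the impurity and partner in excess, and I expect 7.75 % of its catalyst to end as spent catalyst.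

The forecast gives green > ochre > blue > grey > red > amber, with 85 % (72 % to 95 %) first and 5.2 % (4.3 % to 6.2 %) last, holding that “the impurity appears to remove an equal amount of catalyst”.

The flasks give green > grey > ochre > blue > red > amber, with 94.5 % first and 5.07 % last.

    starting material + partner + free catalyst ⇌ product + free catalyst, rate k1*[starting material]*[partner]*[free catalyst] forward; the back reaction follows from the equilibrium constant (K = 190 M⁻¹, k = 12600 M⁻² s⁻¹)
    crystals ⇌ product, rate k2*(cs2 - [product]) while solid is left; crystals form when [product] > cs2 (solubility = 6.10 mM, k = 0.940 min⁻¹)
    2 free catalyst ⇌ resting dimer, settled at all times (K = 1.20 × 10⁵ M⁻¹)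
    free catalyst + impurity → spent catalyst (k = 1.99 × 10⁵ M⁻¹ s⁻¹)

Green holds 7.75 % of its catalyst as spent catalyst, the poison share 7.75 % again, and that loss makes no difference to its product. Green's neighbour with 5.0 mM of starting material has a share of 31.0 %, holds 31.0 % as spent catalyst and reaches 34.4 % of product. Green's product at 12.0 min includes crystals equal to 63.2 % of the starting material charged, and how little product dissolves is one part of its 94.5 %: with that taken away, green gives 88.3 %.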